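**Plan**
- Retrosynthesis: (1) the O–Si bond at C6; (2) the C2–C3 bond of the pyran ring, which opens the 2H-chromene to an isomeric o-ethynylphenyl sec-alkyl ether; (3) the terminal alkyne carbon (aldehyde homologation) and the alkyl C–O bond (Mitsunobu); (4) the chain bond C2'–C3' (vinyllithium plus 2-methyloxetane) and the C4' methyl (carboalumination of an alkyne made from (S)-dihydro-α-ionone).
- Enabling feature: C2 of the pyran ring is bonded to the ring oxygen O1. In the ring-opened isomer it is therefore a tertiary, hydridic O–C–H carbon held 1,5 to the inner alkyne carbon (future C4) on the benzo ring. That C–H plus the C≡C have exactly the oxidation level of the C2–C3 single bond plus the C3=C4 double bond.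
- Forward order: the chain is grown on the cyclohexene unit, joined to the arene as an ether, the aldehyde is turned into the alkyne, the pyran ring is closed last, then the silyl group is removed.
- Stereochemistry: the ring stereocentre (S) comes from (S)-α-ionone; the E-alkene comes from syn-carboalumination; C2 (S) is set in the ring closure by a chiral gold catalyst, whatever the configuration of the ether carbon (both epimers converge).

Key step: step 8

Remark: (S)-(−)-α-ionone of high enantiomeric purity is taken as a purchasable terpene building block; 2-methyloxetane is used as the racemate on purpose, because its stereocentre is erased in step 8.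

**Step 1**
Reactants: 1 (S)-α-ionone, (3E)-4-[(1S)-2,6,6-trimethylcyclohex-2-en-1-yl]but-3-en-2-one
Product: 2 (S)-dihydro-α-ionone, 4-[(1S)-2,6,6-trimethylcyclohex-2-en-1-yl]butan-2-one
Conditions: Cu(OAc)2·H2O (3 mol%), 1,2-bis(diphenylphosphino)benzene (3 mol%), (EtO)2MeSiH (1.5 equiv), t-BuOH (1.5 equiv), toluene, 0 °C to rt
Reagents that add atoms: none
Why: Copper hydride conjugate reduction (the copper enolate is protonated in situ by t-BuOH) should reduce only the enone C=C, since the trisubstituted ring alkene is inert and the near-neutral medium avoids the dienolate that would scramble the allylic ring stereocentre.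

**Step 2**
Reactants: 2 (S)-dihydro-α-ionone
Product: 4 (6S)-6-(but-3-yn-1-yl)-1,5,5-trimethylcyclohex-1-ene, via enol phosphate 3 (not isolated)
Conditions: LiN(i-Pr)2 (1.1 equiv), THF, −78 °C; ClP(O)(OEt)2, −78 °C to rt; then LiN(i-Pr)2 (2.3 equiv), THF, −78 °C to rt; aq. NH4Cl
Reagents that add atoms: none
Why: Kinetic deprotonation at the methyl group, O-phosphorylation and base-induced β-elimination of diethyl phosphate should convert the methyl ketone into the terminal alkyne (enol phosphate route), and the ring stereocentre is not next to any enolizable position.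

**Step 3**
Reactants: 4 (6S)-6-(but-3-yn-1-yl)-1,5,5-trimethylcyclohex-1-ene
Product: 6 (6S)-6-[(3E)-4-iodo-3-methylbut-3-en-1-yl]-1,5,5-trimethylcyclohex-1-ene, via vinylalane 5 (not isolated)
Conditions: Me3Al (2.5 equiv), Cp2ZrCl2 (0.25 equiv), CH2Cl2, 0 °C to rt; then I2, THF, −30 to 0 °C
Reagents that add atoms: trimethylaluminium, C[Al](C)C; iodine, II
Why: Zirconium-catalysed carboalumination (Negishi) adds methyl and aluminium syn across the terminal alkyne with methyl on the inner carbon, and iodinolysis of the C–Al bond with retention should give the E-configured trisubstituted vinyl iodide, while the trisubstituted ring alkene does not react.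

**Step 4**
Reactants: 6 (6S)-6-[(3E)-4-iodo-3-methylbut-3-en-1-yl]-1,5,5-trimethylcyclohex-1-ene; 7 2-methyloxetane (racemic)
Product: 9 (5E)-6-methyl-8-[(1S)-2,6,6-trimethylcyclohex-2-en-1-yl]oct-5-en-2-ol (both C2 epimers), via vinyllithium 8 (not isolated)
Conditions: t-BuLi (2.1 equiv), Et2O, −78 °C; then 7 (1.5 equiv), BF3·OEt2 (1.5 equiv), −78 °C; aq. NH4Cl
Reagents that add atoms: none
Why: Iodine–lithium exchange with retention of alkene geometry gives the vinyllithium, which should open the BF3-activated oxetane by SN2 attack at its unsubstituted CH2 carbon; the carbinol centre forms as both epimers, which is harmless because it is erased in step 8.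

**Step 5**
Reactants: 10 2,5-dihydroxybenzaldehyde
Product: 11 2-hydroxy-5-[(triisopropylsilyl)oxy]benzaldehyde
Conditions: TIPSCl (1.05 equiv), imidazole (2.2 equiv), CH2Cl2, 0 °C to rt
Reagents that add atoms: triisopropylsilyl chloride, CC(C)[Si](Cl)(C(C)C)C(C)C
Why: The 2-OH is tied up in a hydrogen bond to the ortho formyl group and is more hindered, so one equivalent of silyl chloride should protect the 5-OH selectively.

**Step 6**
Reactants: 11 2-hydroxy-5-[(triisopropylsilyl)oxy]benzaldehyde; 9 (5E)-6-methyl-8-[(1S)-2,6,6-trimethylcyclohex-2-en-1-yl]oct-5-en-2-ol (both C2 epimers)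
Product: 12 2-{[(5E)-6-methyl-8-[(1S)-2,6,6-trimethylcyclohex-2-en-1-yl]oct-5-en-2-yl]oxy}-5-[(triisopropylsilyl)oxy]benzaldehyde (both epimers at the O-bearing carbon)
Conditions: PPh3 (1.5 equiv), DIAD (1.5 equiv), THF (0.5 M), 0 °C to rt
Reagents that add atoms: none
Why: Mitsunobu etherification, in which the ortho-formyl phenol is acidic enough to protonate the betaine and displaces the activated secondary alcohol by SN2 (inversion, irrelevant because both epimers are carried on).

**Step 7**
Reactants: 12 2-{[(5E)-6-methyl-8-[(1S)-2,6,6-trimethylcyclohex-2-en-1-yl]oct-5-en-2-yl]oxy}-5-[(triisopropylsilyl)oxy]benzaldehyde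
Product: 13 triisopropyl(3-ethynyl-4-{[(5E)-6-methyl-8-[(1S)-2,6,6-trimethylcyclohex-2-en-1-yl]oct-5-en-2-yl]oxy}phenoxy)silane (both epimers at the O-bearing carbon)
Conditions: dimethyl (1-diazo-2-oxopropyl)phosphonate (1.3 equiv), K2CO3 (2 equiv), MeOH/THF, 0 °C to rt
Reagents that add atoms: dimethyl (1-diazo-2-oxopropyl)phosphonate, CC(=O)C(=[N+]=[N-])P(=O)(OC)OC
Why: Seyferth–Gilbert homologation in the Ohira–Bestmann variant, in which the diazomethylphosphonate anion made in the flask olefinates the non-enolizable aryl aldehyde and loss of N2 with a 1,2-shift gives the terminal aryl alkyne under mild carbonate conditions that the aryl triisopropylsilyl ether should survive.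

**Step 8**
Reactants: 13 triisopropyl(3-ethynyl-4-{[(5E)-6-methyl-8-[(1S)-2,6,6-trimethylcyclohex-2-en-1-yl]oct-5-en-2-yl]oxy}phenoxy)silane (both epimers)
Product: 14 triisopropyl{[(2S)-2-methyl-2-{(3E)-4-methyl-6-[(1S)-2,6,6-trimethylcyclohex-2-en-1-yl]hex-3-en-1-yl}-2H-chromen-6-yl]oxy}silane
Conditions: DTBM-SEGPHOS(AuCl)2 (5 mol%), AgNTf2 (10 mol%), 4 Å molecular sieves, 1,2-dichloroethane, 50 °C, dark (the ligand antipode that gives 2S is to be fixed on a model ether)
Reagents that add atoms: none
Why: Proposed new method: a cationic monovalent gold centre π-activates the ethynyl group, the hydride of the tertiary O–C–H carbon migrates 1,5 through a six-membered transition state to the aryl-bearing alkyne carbon (future C4), and the resulting vinylgold carbon (future C3) attacks the planar aryl oxocarbenium carbon (future C2) with loss of gold. The closest known reaction type is the π-acid-catalysed 1,5-hydride shift/cyclization (internal redox hydroalkylation) of alkynyl ethers, for which enantioselective gold-catalysed variants with chiral bisphosphine ligands exist for amine hydride donors. The pyran ring closes in a 6-endo-trig sense at the O1=C2 π bond, with C3 replacing gold with retention of the cis-alkene geometry that anti hydride addition has set. The C2 stereocentre of 13 is erased in the hydride transfer, so both epimers pass through one oxocarbenium–vinylgold zwitterion whose two twist senses about the aryl–O bond should interconvert by a low-barrier torsion, and the chiral bisphosphine on the gold atom bound to the attacking carbon differentiates the two faces, which makes the step enantioconvergent at C2 while the remote ring stereocentre is untouched. The step needs site selectivity for 1,5-hydride delivery over oxygen attack on the alkyne and over reaction of the two chain alkenes. This is secured by the tertiary oxygen-activated C–H held five atoms from the Markovnikov alkyne carbon, by the para-silyloxy donor that raises the hydride-donor power of O1, and by the poor leaving-group ability of a secondary alkyl group on oxygen, which makes oxonium formation unproductive.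

**Step 9**
Reactants: 14 triisopropyl{[(2S)-2-methyl-2-{(3E)-4-methyl-6-[(1S)-2,6,6-trimethylcyclohex-2-en-1-yl]hex-3-en-1-yl}-2H-chromen-6-yl]oxy}silane
Product: 15 (2S)-2-methyl-2-{(3E)-4-methyl-6-[(1S)-2,6,6-trimethylcyclohex-2-en-1-yl]hex-3-en-1-yl}-2H-chromen-6-ol
Conditions: TBAF (1.1 equiv), AcOH (1.1 equiv), THF, 0 °C, argon
Reagents that add atoms: none
Why: Fluoride cleaves the aryl O–Si bond (desilylation) under buffered conditions that should leave the 2H-chromene, the alkenes and both stereocentres untouched.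

**Compound list**
1 | (S)-α-ionone, (3E)-4-[(1S)-2,6,6-trimethylcyclohex-2-en-1-yl]but-3-en-2-one | CC1=CCCC(C)(C)[C@@H]1/C=C/C(C)=O | starting material
2 | (S)-dihydro-α-ionone, 4-[(1S)-2,6,6-trimethylcyclohex-2-en-1-yl]butan-2-one | CC1=CCCC(C)(C)[C@@H]1CCC(C)=O | intermediate
3 | diethyl 4-[(1S)-2,6,6-trimethylcyclohex-2-en-1-yl]but-1-en-2-yl phosphate (enol phosphate) | CC1=CCCC(C)(C)[C@@H]1CCC(=C)OP(=O)(OCC)OCC | intermediate (not isolated)
4 | (6S)-6-(but-3-yn-1-yl)-1,5,5-trimethylcyclohex-1-ene | CC1=CCCC(C)(C)[C@@H]1CCC#C | intermediate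
5 | dimethyl{(1E)-2-methyl-4-[(1S)-2,6,6-trimethylcyclohex-2-en-1-yl]but-1-en-1-yl}aluminium (vinylalane) | CC1=CCCC(C)(C)[C@@H]1CC/C(C)=C/[Al](C)C | intermediate (not isolated)
6 | (6S)-6-[(3E)-4-iodo-3-methylbut-3-en-1-yl]-1,5,5-trimethylcyclohex-1-ene | CC1=CCCC(C)(C)[C@@H]1CC/C(C)=C/I | intermediate
7 | 2-methyloxetane (racemic) | CC1CCO1 | starting material
8 | {(1E)-2-methyl-4-[(1S)-2,6,6-trimethylcyclohex-2-en-1-yl]but-1-en-1-yl}lithium (vinyllithium) | CC1=CCCC(C)(C)[C@@H]1CC/C(C)=C/[Li] | intermediate (not isolated)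
9 | (5E)-6-methyl-8-[(1S)-2,6,6-trimethylcyclohex-2-en-1-yl]oct-5-en-2-ol (both C2 epimers) | CC1=CCCC(C)(C)[C@@H]1CC/C(C)=C/CCC(C)O | intermediate
10 | 2,5-dihydroxybenzaldehyde | O=Cc1cc(O)ccc1O | starting material
11 | 2-hydroxy-5-[(triisopropylsilyl)oxy]benzaldehyde | O=Cc1cc(O[Si](C(C)C)(C(C)C)C(C)C)ccc1O | intermediate
12 | 2-{[(5E)-6-methyl-8-[(1S)-2,6,6-trimethylcyclohex-2-en-1-yl]oct-5-en-2-yl]oxy}-5-[(triisopropylsilyl)oxy]benzaldehyde (both epimers at the O-bearing carbon) | CC1=CCCC(C)(C)[C@@H]1CC/C(C)=C/CCC(C)Oc1ccc(O[Si](C(C)C)(C(C)C)C(C)C)cc1C=O | intermediate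
13 | triisopropyl(3-ethynyl-4-{[(5E)-6-methyl-8-[(1S)-2,6,6-trimethylcyclohex-2-en-1-yl]oct-5-en-2-yl]oxy}phenoxy)silane (both epimers at the O-bearing carbon) | CC1=CCCC(C)(C)[C@@H]1CC/C(C)=C/CCC(C)Oc1ccc(O[Si](C(C)C)(C(C)C)C(C)C)cc1C#C | intermediate
14 | triisopropyl{[(2S)-2-methyl-2-{(3E)-4-methyl-6-[(1S)-2,6,6-trimethylcyclohex-2-en-1-yl]hex-3-en-1-yl}-2H-chromen-6-yl]oxy}silane | CC1=CCCC(C)(C)[C@@H]1CC/C(C)=C/CC[C@@]1(C)C=Cc2cc(O[Si](C(C)C)(C(C)C)C(C)C)ccc2O1 | intermediate
15 | (2S)-2-methyl-2-{(3E)-4-methyl-6-[(1S)-2,6,6-trimethylcyclohex-2-en-1-yl]hex-3-en-1-yl}-2H-chromen-6-ol | CC1=CCCC(C)(C)[C@@H]1CC/C(C)=C/CC[C@@]1(C)C=Cc2cc(O)ccc2O1 | target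

**Step count**
Total: 9 steps. Longest linear sequence: 8 steps (steps 1–4 and 6–9, from 1 to 15).

**Steps most likely to fail**

Step 8. Three processes could spoil it. Ring closure could outrun torsional equilibration of the zwitterion, so that each ether epimer keeps a memory of its configuration and no funnelling occurs. The catalyst could discriminate poorly between the methyl group and the CH2 chain on the oxocarbenium faces. Oxygen attack on the activated alkyne with loss of the side chain could divert material to a benzofuran.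
The fallback uses known chemistry, sets out from 9 and comes back at 14. Alcohol 9 is oxidized with Dess–Martin periodinane to (5E)-6-methyl-8-[(1S)-2,6,6-trimethylcyclohex-2-en-1-yl]oct-5-en-2-one F1. Addition of HC≡CMgBr in THF gives (6E)-3,7-dimethyl-9-[(1S)-2,6,6-trimethylcyclohex-2-en-1-yl]non-6-en-1-yn-3-ol F2 as both C3 epimers. Treatment with (CF3CO)2O and DBU in MeCN at −5 °C forms the propargylic trifluoroacetate F3 in the flask. This is coupled under CuCl2·2H2O catalysis with 4-[(triisopropylsilyl)oxy]phenol F4 (from monosilylation of hydroquinone) to give the aryl 1,1-dialkylpropargyl ether F5. Heating F5 in N,N-diethylaniline at about 170 °C should trigger the aromatic propargyl Claisen rearrangement, 1,5-hydrogen shift and oxa-6π electrocyclization. This gives 14 together with its (2R) epimer F6, which is removed by preparative HPLC on a chiral stationary phase.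

Step 6. The activated secondary alcohol could undergo E2 elimination, or the hindered, hydrogen-bonded phenol could attack too slowly.
The fallback sets out from 9 and comes back at 12. Alcohol 9 is converted with MsCl and Et3N into (5E)-6-methyl-8-[(1S)-2,6,6-trimethylcyclohex-2-en-1-yl]oct-5-en-2-yl methanesulfonate F7. This is displaced by the caesium phenoxide of 11 (Cs2CO3, DMF, 60 °C) in a Williamson alkylation that needs no redox condensation.

Step 4. The vinyllithium could attack the substituted oxetane carbon, the oxetane could oligomerize under BF3, or the vinyllithium could be protonated.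
The fallback sets out from 6 and comes back at 9. But-3-en-2-ol is silylated to tert-butyl(but-3-en-2-yloxy)dimethylsilane F8. Hydroboration with 9-BBN gives 9-{3-[(tert-butyldimethylsilyl)oxy]butyl}-9-borabicyclo[3.3.1]nonane F9. This is joined to vinyl iodide 6 in a B-alkyl Suzuki–Miyaura coupling (PdCl2(dppf) cat., aq. K3PO4, THF/DMF, rt) with retention of the E geometry. The product, tert-butyldimethyl{[(5E)-6-methyl-8-[(1S)-2,6,6-trimethylcyclohex-2-en-1-yl]oct-5-en-2-yl]oxy}silane F10, gives 9 on treatment with TBAF.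

**Further compounds**
F1 | step 8 | (5E)-6-methyl-8-[(1S)-2,6,6-trimethylcyclohex-2-en-1-yl]oct-5-en-2-one | CC1=CCCC(C)(C)[C@@H]1CC/C(C)=C/CCC(C)=O
F2 | step 8 | (6E)-3,7-dimethyl-9-[(1S)-2,6,6-trimethylcyclohex-2-en-1-yl]non-6-en-1-yn-3-ol (both C3 epimers) | CC1=CCCC(C)(C)[C@@H]1CC/C(C)=C/CCC(C)(O)C#C
F3 | step 8 | (6E)-3,7-dimethyl-9-[(1S)-2,6,6-trimethylcyclohex-2-en-1-yl]non-6-en-1-yn-3-yl trifluoroacetate (both C3 epimers) | CC1=CCCC(C)(C)[C@@H]1CC/C(C)=C/CCC(C)(C#C)OC(=O)C(F)(F)F
F4 | step 8 | 4-[(triisopropylsilyl)oxy]phenol | Oc1ccc(O[Si](C(C)C)(C(C)C)C(C)C)cc1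
F5 | step 8 | triisopropyl(4-{[(6E)-3,7-dimethyl-9-[(1S)-2,6,6-trimethylcyclohex-2-en-1-yl]non-6-en-1-yn-3-yl]oxy}phenoxy)silane (both C3 epimers) | CC1=CCCC(C)(C)[C@@H]1CC/C(C)=C/CCC(C)(C#C)Oc1ccc(O[Si](C(C)C)(C(C)C)C(C)C)cc1
F6 | step 8 | triisopropyl{[(2R)-2-methyl-2-{(3E)-4-methyl-6-[(1S)-2,6,6-trimethylcyclohex-2-en-1-yl]hex-3-en-1-yl}-2H-chromen-6-yl]oxy}silane | CC1=CCCC(C)(C)[C@@H]1CC/C(C)=C/CC[C@]1(C)C=Cc2cc(O[Si](C(C)C)(C(C)C)C(C)C)ccc2O1
F7 | step 6 | (5E)-6-methyl-8-[(1S)-2,6,6-trimethylcyclohex-2-en-1-yl]oct-5-en-2-yl methanesulfonate (both C2 epimers) | CC1=CCCC(C)(C)[C@@H]1CC/C(C)=C/CCC(C)OS(C)(=O)=O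
F8 | step 4 | tert-butyl(but-3-en-2-yloxy)dimethylsilane (racemic) | C=CC(C)O[Si](C)(C)C(C)(C)C
F9 | step 4 | 9-{3-[(tert-butyldimethylsilyl)oxy]butyl}-9-borabicyclo[3.3.1]nonane | CC(CCB1C2CCCC1CCC2)O[Si](C)(C)C(C)(C)C
F10 | step 4 | tert-butyldimethyl{[(5E)-6-methyl-8-[(1S)-2,6,6-trimethylcyclohex-2-en-1-yl]oct-5-en-2-yl]oxy}silane (both C2 epimers) | CC1=CCCC(C)(C)[C@@H]1CC/C(C)=C/CCC(C)O[Si](C)(C)C(C)(C)C
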